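**Retrosynthetic overview**
- The target is a 5-hydroxyflavone. The last operations are hydrogenolysis of two benzyl ethers on ring B and chelation-controlled cleavage of the peri (C5) methyl ether of a 5,6,7,8-tetramethoxyflavone.
- Ring C (the pyranone) is the only ring built. It is closed by oxidative cyclisation of a 2'-hydroxychalcone.
- The chalcone comes from the key C–C bond formation, an intermolecular Claisen–Schmidt aldol condensation of a ring A acetophenone with a ring B benzaldehyde.
- The ring A ketone is made from a commercial trimethoxyphenol by C-acetylation, bromination and copper-catalysed methoxylation.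
- The ring B aldehyde is made from a commercial methoxy-hydroquinone by bis-benzylation and Vilsmeier formylation.

Assumption: the target has no stereocentre and is achiral, so no enantiocontrol is needed; the only stereo-element on the route is the E alkene of the chalcone, and the racemic intermediates 9 and 11 lose their stereocentres on the way.

**Step 1**
Reactants: 1 3,4,5-trimethoxyphenol
Product: 2 1-(6-hydroxy-2,3,4-trimethoxyphenyl)ethan-1-one
Conditions: AcOH (solvent and acyl donor), BF3·OEt2 (3 equiv), 90 °C, 3 h; then ice-water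
Reagents that add atoms: acetic acid, CC(=O)O
Why: BF3-promoted Friedel–Crafts (Fries-type) C-acylation occurs at the free position ortho to the phenol and para to a methoxy group (both such positions are equivalent), giving the hydrogen-bonded o-hydroxy ketone.

**Step 2**
Reactants: 2 1-(6-hydroxy-2,3,4-trimethoxyphenyl)ethan-1-one
Product: 3 1-(3-bromo-2-hydroxy-4,5,6-trimethoxyphenyl)ethan-1-one
Conditions: NBS (1.05 equiv), MeCN, 0 °C to rt, dark
Reagents that add atoms: N-bromosuccinimide, O=C1CCC(=O)N1Br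
Why: Electrophilic aromatic bromination takes the single remaining ring C–H, which is ortho to the phenol and strongly activated, in preference to the acetyl methyl group.

**Step 3**
Reactants: 3 1-(3-bromo-2-hydroxy-4,5,6-trimethoxyphenyl)ethan-1-one
Product: 4 1-(2-hydroxy-3,4,5,6-tetramethoxyphenyl)ethan-1-one
Conditions: NaOMe (6 equiv, 25% in MeOH), CuBr (0.2 equiv), DMF, 110 °C, N2; then 2 M HCl
Reagents that add atoms: sodium methoxide, [Na+].[O-]C
Why: Copper-catalysed Ullmann-type methoxylation of an o-bromophenol (the same reaction that turns 5-bromovanillin into syringaldehyde) replaces Br by OMe, while the hindered ketone only enolises reversibly.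

**Step 4**
Reactants: 5 2-methoxybenzene-1,4-diol (methoxyhydroquinone)
Product: 6 1,4-bis(benzyloxy)-2-methoxybenzene
Conditions: BnBr (2.4 equiv), K2CO3 (3 equiv), DMF, 60 °C, N2
Reagents that add atoms: benzyl bromide, BrCc1ccccc1
Why: Williamson ether synthesis; both phenoxides are alkylated by the reactive benzylic bromide, and exclusion of air prevents quinone formation.

**Step 5**
Reactants: 6 1,4-bis(benzyloxy)-2-methoxybenzene
Product: 8 2,5-bis(benzyloxy)-4-methoxybenzaldehyde, via aryl iminium chloride 7 (not isolated)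
Conditions: POCl3 (1.5 equiv), DMF, 0 to 70 °C; then ice-water, 1 h
Reagents that add atoms: N,N-dimethylformamide, CN(C)C=O; water, O
Why: Vilsmeier–Haack formylation attacks the unhindered position para to the methoxy group and ortho to a benzyloxy group (as 1,2,4-trimethoxybenzene gives 2,4,5-trimethoxybenzaldehyde), and the iminium salt is hydrolysed on work-up.

**Step 6**
Reactants: 4 1-(2-hydroxy-3,4,5,6-tetramethoxyphenyl)ethan-1-one; 8 2,5-bis(benzyloxy)-4-methoxybenzaldehyde
Product: 10 (E)-3-[2,5-bis(benzyloxy)-4-methoxyphenyl]-1-(2-hydroxy-3,4,5,6-tetramethoxyphenyl)prop-2-en-1-one, via racemic aldol adduct 9 (not isolated)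
Conditions: KOH (10 equiv, 50% aq.), EtOH, rt, 36 h; then 2 M HCl, 0 °C
Reagents that add atoms: none
Why: Claisen–Schmidt crossed aldol condensation: the ketone enolate adds to the non-enolisable aldehyde and E1cB dehydration gives the conjugated, thermodynamically preferred E enone.

**Step 7**
Reactants: 10 (E)-3-[2,5-bis(benzyloxy)-4-methoxyphenyl]-1-(2-hydroxy-3,4,5,6-tetramethoxyphenyl)prop-2-en-1-one
Product: 12 2-[2,5-bis(benzyloxy)-4-methoxyphenyl]-5,6,7,8-tetramethoxy-4H-chromen-4-one, via racemic flavanone 11 (not isolated)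
Conditions: I2 (0.1 equiv), DMSO, 130 °C, 4 h; then aq. Na2S2O3 wash
Reagents that add atoms: none
Why: Iodine/DMSO oxidative cyclisation: intramolecular oxa-Michael addition of the 2'-phenol closes ring C, and iodine-mediated dehydrogenation (HI reoxidised by DMSO) gives the flavone and removes the transient C2 stereocentre.

**Step 8**
Reactants: 12 2-[2,5-bis(benzyloxy)-4-methoxyphenyl]-5,6,7,8-tetramethoxy-4H-chromen-4-one
Product: 13 2-(2,5-dihydroxy-4-methoxyphenyl)-5,6,7,8-tetramethoxy-4H-chromen-4-one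
Conditions: H2 (1 atm), 10% Pd/C, EtOAc–MeOH 1:1, rt; filter under N2
Reagents that add atoms: none
Why: Catalytic hydrogenolysis cleaves the two benzylic C–O bonds under mild conditions that leave the chromone double bond and the methyl ethers intact.

**Step 9**
Reactants: 13 2-(2,5-dihydroxy-4-methoxyphenyl)-5,6,7,8-tetramethoxy-4H-chromen-4-one
Product: 15 2-(2,5-dihydroxy-4-methoxyphenyl)-5-hydroxy-6,7,8-trimethoxy-4H-chromen-4-one, via tris(dichloroboryl) ester 14 (not isolated)
Conditions: BCl3 (5 equiv, 1 M in CH2Cl2), CH2Cl2, −78 to 0 °C, 2 h; then 1 M aq. HCl, rt, 30 min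
Reagents that add atoms: none
Why: Chelation-controlled Lewis-acid ether cleavage: BCl3 bound to the C4 carbonyl delivers chloride only to the methyl of the peri 5-OMe through a six-membered chelate, so the other four methyl ethers survive and aqueous work-up frees the phenols.

**Compound list**
1 | 3,4,5-trimethoxyphenol | COc1cc(O)cc(OC)c1OC | starting material
2 | 1-(6-hydroxy-2,3,4-trimethoxyphenyl)ethan-1-one | CC(=O)c1c(O)cc(OC)c(OC)c1OC | intermediate
3 | 1-(3-bromo-2-hydroxy-4,5,6-trimethoxyphenyl)ethan-1-one | CC(=O)c1c(O)c(Br)c(OC)c(OC)c1OC | intermediate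
4 | 1-(2-hydroxy-3,4,5,6-tetramethoxyphenyl)ethan-1-one | CC(=O)c1c(O)c(OC)c(OC)c(OC)c1OC | intermediate
5 | 2-methoxybenzene-1,4-diol (methoxyhydroquinone) | COc1cc(O)ccc1O | starting material
6 | 1,4-bis(benzyloxy)-2-methoxybenzene | COc1cc(OCc2ccccc2)ccc1OCc1ccccc1 | intermediate
7 | N-{[2,5-bis(benzyloxy)-4-methoxyphenyl]methylidene}-N-methylmethanaminium chloride (not isolated) | C[N+](C)=Cc1cc(OCc2ccccc2)c(OC)cc1OCc1ccccc1.[Cl-] | intermediate
8 | 2,5-bis(benzyloxy)-4-methoxybenzaldehyde | O=Cc1cc(OCc2ccccc2)c(OC)cc1OCc1ccccc1 | intermediate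
9 | racemic 3-[2,5-bis(benzyloxy)-4-methoxyphenyl]-3-hydroxy-1-(2-hydroxy-3,4,5,6-tetramethoxyphenyl)propan-1-one (not isolated) | COc1cc(OCc2ccccc2)c(C(O)CC(=O)c2c(O)c(OC)c(OC)c(OC)c2OC)cc1OCc1ccccc1 | intermediate
10 | (E)-3-[2,5-bis(benzyloxy)-4-methoxyphenyl]-1-(2-hydroxy-3,4,5,6-tetramethoxyphenyl)prop-2-en-1-one | COc1cc(OCc2ccccc2)c(/C=C/C(=O)c2c(O)c(OC)c(OC)c(OC)c2OC)cc1OCc1ccccc1 | intermediate
11 | racemic 2-[2,5-bis(benzyloxy)-4-methoxyphenyl]-5,6,7,8-tetramethoxychroman-4-one (not isolated) | COc1cc(OCc2ccccc2)c(C2CC(=O)c3c(OC)c(OC)c(OC)c(OC)c3O2)cc1OCc1ccccc1 | intermediate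
12 | 2-[2,5-bis(benzyloxy)-4-methoxyphenyl]-5,6,7,8-tetramethoxy-4H-chromen-4-one | COc1cc(OCc2ccccc2)c(-c2cc(=O)c3c(OC)c(OC)c(OC)c(OC)c3o2)cc1OCc1ccccc1 | intermediate
13 | 2-(2,5-dihydroxy-4-methoxyphenyl)-5,6,7,8-tetramethoxy-4H-chromen-4-one | COc1cc(O)c(-c2cc(=O)c3c(OC)c(OC)c(OC)c(OC)c3o2)cc1O | intermediate
14 | 2-{2,5-bis[(dichloroboranyl)oxy]-4-methoxyphenyl}-5-[(dichloroboranyl)oxy]-6,7,8-trimethoxy-4H-chromen-4-one (not isolated) | COc1cc(OB(Cl)Cl)c(-c2cc(=O)c3c(OB(Cl)Cl)c(OC)c(OC)c(OC)c3o2)cc1OB(Cl)Cl | intermediate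
15 | 2-(2,5-dihydroxy-4-methoxyphenyl)-5-hydroxy-6,7,8-trimethoxy-4H-chromen-4-one (5,2',5'-trihydroxy-6,7,8,4'-tetramethoxyflavone) | COc1cc(O)c(-c2cc(=O)c3c(O)c(OC)c(OC)c(OC)c3o2)cc1O | target

**Totals**
Total step count: 9 (steps 1–3 make the ring A ketone, steps 4–5 the ring B aldehyde, steps 6–9 join and finish).
Longest linear sequence: 7 steps (1, 2, 3, 6, 7, 8, 9).

**Steps most likely to fail, with fallbacks**

Step 3 (copper-catalysed methoxylation; risks are hydrodebromination and base-induced ketone side reactions). The fallback installs the missing oxygen by formylation and Dakin oxidation instead of C–O coupling. It sets out from compound 2 and comes back at compound 4. Duff formylation of 2 (hexamethylenetetramine, CF3CO2H, 90 °C, then aq. HCl) at the same single free position gives 3-acetyl-2-hydroxy-4,5,6-trimethoxybenzaldehyde F1. Dakin oxidation (H2O2 1.05 equiv, aq. NaOH, 0 °C) of the aldehyde, which is far more reactive than the hindered ketone, gives the catechol 1-(2,3-dihydroxy-4,5,6-trimethoxyphenyl)ethan-1-one F2 with loss of formate. Methylation of its dianion (NaH 2.2 equiv, DMSO, then MeI 1.0 equiv) occurs at the more basic, non-chelated 3-phenoxide and delivers compound 4.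

Step 7 (iodine/DMSO oxidative cyclisation; risks are benzyl ether loss through HI, ring iodination of the electron-rich ring B and stalling at the flavanone). The fallback builds ring C without an oxidation step, through a 1,3-diketone made by an intermolecular Claisen condensation. It sets out from compound 8 (with compound 4 as partner) and comes back at compound 12. Pinnick oxidation of 8 (NaClO2, NaH2PO4, 2-methyl-2-butene, t-BuOH/H2O) gives 2,5-bis(benzyloxy)-4-methoxybenzoic acid F3, which (COCl)2 with catalytic DMF in CH2Cl2 converts into 2,5-bis(benzyloxy)-4-methoxybenzoyl chloride F4. The lithium dianion of ketone 4 (LiN(SiMe3)2 3.2 equiv, THF, −78 °C) is C-acylated by the acid chloride to give 1-[2,5-bis(benzyloxy)-4-methoxyphenyl]-3-(2-hydroxy-3,4,5,6-tetramethoxyphenyl)propane-1,3-dione F5. Acid-catalysed cyclodehydration (p-TsOH, toluene, reflux) then gives flavone 12.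

Step 9 (selective 5-O-demethylation on the fully elaborated triol; risks are over-cleavage of the 6-OMe or 4'-OMe and oxidation of the hydroquinone). The fallback frees the future 5-OH early, on the simple ketone, so that no methyl ether is cleaved at the end. It sets out from compound 4 and comes back at compound 15. BCl3 (1.5 equiv, CH2Cl2, 0 °C) cleaves only the methoxy ortho to the acetyl group of 4 to give the symmetrical 1-(2,6-dihydroxy-3,4,5-trimethoxyphenyl)ethan-1-one F6. Claisen–Schmidt condensation with aldehyde 8 (KOH, EtOH, 40 °C) gives (E)-3-[2,5-bis(benzyloxy)-4-methoxyphenyl]-1-(2,6-dihydroxy-3,4,5-trimethoxyphenyl)prop-2-en-1-one F7. I2/DMSO cyclisation, where either phenol gives the same product, furnishes 2-[2,5-bis(benzyloxy)-4-methoxyphenyl]-5-hydroxy-6,7,8-trimethoxy-4H-chromen-4-one F8. Hydrogenolysis (H2, 10% Pd/C, EtOAc–MeOH) then gives target 15 directly.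

**Further compounds**
F1 | step 3 | 3-acetyl-2-hydroxy-4,5,6-trimethoxybenzaldehyde | CC(=O)c1c(O)c(C=O)c(OC)c(OC)c1OC
F2 | step 3 | 1-(2,3-dihydroxy-4,5,6-trimethoxyphenyl)ethan-1-one | CC(=O)c1c(O)c(O)c(OC)c(OC)c1OC
F3 | step 7 | 2,5-bis(benzyloxy)-4-methoxybenzoic acid | OC(=O)c1cc(OCc2ccccc2)c(OC)cc1OCc1ccccc1
F4 | step 7 | 2,5-bis(benzyloxy)-4-methoxybenzoyl chloride | ClC(=O)c1cc(OCc2ccccc2)c(OC)cc1OCc1ccccc1
F5 | step 7 | 1-[2,5-bis(benzyloxy)-4-methoxyphenyl]-3-(2-hydroxy-3,4,5,6-tetramethoxyphenyl)propane-1,3-dione | COc1cc(OCc2ccccc2)c(C(=O)CC(=O)c2c(O)c(OC)c(OC)c(OC)c2OC)cc1OCc1ccccc1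
F6 | step 9 | 1-(2,6-dihydroxy-3,4,5-trimethoxyphenyl)ethan-1-one | CC(=O)c1c(O)c(OC)c(OC)c(OC)c1O
F7 | step 9 | (E)-3-[2,5-bis(benzyloxy)-4-methoxyphenyl]-1-(2,6-dihydroxy-3,4,5-trimethoxyphenyl)prop-2-en-1-one | COc1cc(OCc2ccccc2)c(/C=C/C(=O)c2c(O)c(OC)c(OC)c(OC)c2O)cc1OCc1ccccc1
F8 | step 9 | 2-[2,5-bis(benzyloxy)-4-methoxyphenyl]-5-hydroxy-6,7,8-trimethoxy-4H-chromen-4-one | COc1cc(OCc2ccccc2)c(-c2cc(=O)c3c(O)c(OC)c(OC)c(OC)c3o2)cc1OCc1ccccc1
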